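The target is the C3a-stearate of (+)-lariciresinol. It has one oxolane ring (O1, C2 with a guaiacyl group, C3 with C3a–O–stearoyl, C4 with the benzylic C4a, C5), is (2S,3R,4R), and is 2,3-trans and 3,4-cis.
Enabling feature: C4 joins the ring bond C3–C4 and, one atom further out, the C4a–aryl bond, and C3a is already an acyloxy carbon. C3=C3a can therefore be drawn as an enol stearate that accepts a C4 radical and holds the spin beside oxygen until a hydrogen atom arrives.
Cuts, in retrosynthetic order: the two phenolic O–benzyl bonds; C4a–aryl together with C3–C4 (one radical cascade); C3a–O (acid added across an alkyne); O1–C5 (O-allylation); C2–C3 (ethynylation of O-benzylvanillin).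
Forward: the chain C3a≡C3–C2(Ar)–O1–C5–C4=C4a is assembled in four steps and a diazonium salt in three. The cascade then attaches the second arene and closes the only ring, and debenzylation finishes the route.
Stereochemistry: C2 comes from a lipase resolution of the propargylic alcohol. C3 and C4 are set from C2 in the 5-exo transition state, where allylic strain of the Z-enol ester gives 2,3-trans and the cis preference of a radical substituted at its own carbon gives 3,4-cis.

Key step: step 8

Remark: the oxolane locants (O1, C2, C3, C3a, C4, C4a, C5) denote the same atoms in every open-chain precursor. The geometry of the enol ester is not recorded in the target, because C3a ends as CH2.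

Step 1
Reactants: 1 4-(benzyloxy)-3-methoxybenzaldehyde (O-benzylvanillin)
Product: 3 rac-1-[4-(benzyloxy)-3-methoxyphenyl]prop-2-yn-1-ol, via bromomagnesium alkoxide 2 (not isolated)
Conditions: HC≡CMgBr (0.5 M in THF, 1.3 equiv), THF, 0 °C to rt; sat. aq NH4Cl
Reagents that add atoms: ethynylmagnesium bromide, C#C[Mg]Br
Why: Grignard 1,2-addition of an alkynyl nucleophile to a non-enolisable aromatic aldehyde should form C2–C3 cleanly, and the carbinol centre is deliberately left racemic for the resolution that follows.

Step 2
Reactants: 3 rac-1-[4-(benzyloxy)-3-methoxyphenyl]prop-2-yn-1-ol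
Product: 4 (S)-1-[4-(benzyloxy)-3-methoxyphenyl]prop-2-yn-1-ol
Conditions: Novozym 435 (immobilised Candida antarctica lipase B), vinyl acetate (5 equiv), MTBE, 40 °C, run to just past half conversion (chiral HPLC control); chromatography
Reagents that add atoms: none
Why: In this lipase-catalysed kinetic resolution by irreversible transesterification, the empirical pocket-size rule for secondary alcohols puts the aryl group in the large pocket and the slim ethynyl group in the medium pocket, so the (R)-alcohol should be acetylated while the (S)-alcohol, from a substrate class known to resolve well with this enzyme, is left unreacted and separated.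

Step 3
Reactants: 4 (S)-1-[4-(benzyloxy)-3-methoxyphenyl]prop-2-yn-1-ol; 5 allyl bromide
Product: 7 (S)-4-[1-(allyloxy)prop-2-yn-1-yl]-1-(benzyloxy)-2-methoxybenzene, via sodium alkoxide 6 (not isolated)
Conditions: NaH (1.1 equiv), THF, 0 °C; then 5 (1.5 equiv), Bu4NI (cat.), 0 °C to rt
Reagents that add atoms: none
Why: In this Williamson ether synthesis the secondary alkoxide is alkylated at oxygen by the reactive allylic bromide (O1–C5 bond) without touching any bond to C2, so the configuration is kept, and one equivalent of NaH in THF at or below room temperature should avoid propargyl-to-allenyl isomerisation.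

Step 4
Reactants: 7 (S)-4-[1-(allyloxy)prop-2-yn-1-yl]-1-(benzyloxy)-2-methoxybenzene; 8 stearic acid
Product: 9 (S,Z)-3-(allyloxy)-3-[4-(benzyloxy)-3-methoxyphenyl]prop-1-en-1-yl stearate
Conditions: 8 (1.0 equiv), Ru(methallyl)2(dppb) (2 mol %; methallyl = η3-2-methylallyl, dppb = 1,4-bis(diphenylphosphino)butane), toluene, 65 °C, Ar; filtration through Et3N-deactivated silica
Reagents that add atoms: none
Why: In this ruthenium-catalysed anti-Markovnikov hydro-acyloxylation of a terminal alkyne, the carboxylate attacks the electrophilic carbon of a ruthenium vinylidene formed from C3≡C3a and protonolysis delivers the formal trans-addition product, the Z-enol ester, a reaction known for aliphatic acids and for propargylic ethers that leaves C2 untouched.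

Step 5
Reactants: 10 2-methoxy-4-nitrophenol
Product: 11 1-(benzyloxy)-2-methoxy-4-nitrobenzene
Conditions: BnBr (1.1 equiv), K2CO3 (1.5 equiv), DMF, 60 °C
Reagents that add atoms: benzyl bromide, BrCc1ccccc1
Why: Williamson O-benzylation of an acidic nitrophenol is routine and installs the same phenol protection as in 1, so that a single final operation frees both phenols.

Step 6
Reactants: 11 1-(benzyloxy)-2-methoxy-4-nitrobenzene
Product: 12 4-(benzyloxy)-3-methoxyaniline
Conditions: Fe powder, NH4Cl, EtOH/H2O 4:1, 80 °C
Reagents that add atoms: none
Why: Béchamp-type iron reduction converts the nitro group into the amine under near-neutral conditions that, unlike hydrogenation over palladium, do not cleave the benzyl ether.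

Step 7
Reactants: 12 4-(benzyloxy)-3-methoxyaniline
Product: 13 4-(benzyloxy)-3-methoxybenzenediazonium tetrafluoroborate
Conditions: t-BuONO (1.3 equiv), HBF4 (48 % aq, 2 equiv), EtOH, 0 °C; precipitation with Et2O
Reagents that add atoms: tert-butyl nitrite, CC(C)(C)ON=O; tetrafluoroboric acid, [H+].F[B-](F)(F)F
Why: Diazotisation of the aniline by the nitrosonium equivalent in the presence of HBF4 should give the tetrafluoroborate, which for a para-alkoxy arene is a stable solid that precipitates with ether and can be stored cold.

Step 8
Reactants: 9 (S,Z)-3-(allyloxy)-3-[4-(benzyloxy)-3-methoxyphenyl]prop-1-en-1-yl stearate; 13 4-(benzyloxy)-3-methoxybenzenediazonium tetrafluoroborate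
Product: 17 [(2S,3R,4R)-2-[4-(benzyloxy)-3-methoxyphenyl]-4-[4-(benzyloxy)-3-methoxybenzyl]oxolan-3-yl]methyl stearate, via aryl radical 14 (not isolated), via open-chain C4 radical 15 (not isolated), via cyclised C3a radical 16 (not isolated)
Conditions: Ru(bpy)3Cl2·6H2O (2 mol %), Hantzsch ester (3 equiv), NaHCO3 (3 equiv), 9 (0.2 M), 13 (2.5 equiv, fed over 6 h as a MeCN solution kept in the dark), MeCN/acetone 2:1, degassed, blue LEDs (450 nm), 20–25 °C
Reagents that add atoms: none
Why: Photoexcited Ru(bpy)3Cl2 (divalent ruthenium) passes one electron to 13, N2 leaves, aryl radical 14 adds to the unsubstituted C4a terminus of the allyl ether (C4a–aryl bond) to give secondary radical 15, and Hantzsch ester returns the trivalent ruthenium to the divalent state. Radical 15 closes the oxolane in the 5-exo-trig mode by attack of C4 on C3 of the enol stearate (C3–C4 bond), the regiochemistry that leaves the spin of 16 on C3a beside the acyloxy oxygen, and a hydrogen atom from Hantzsch ester or its radical cation then gives 17, the dihydropyridyl radical so released being able to reduce more 13 and carry a chain. The closest known reaction type is the reductive Meerwein-type arylation of diallyl-ether 1,6-dienes, in which aryl radical addition, 5-exo closure and hydrogen capture follow each other in the same order; 9 is such a diene with an acyloxy group on the far alkene terminus. C3 is controlled by the resident C2 centre: allylic 1,3-strain against the Z-acyloxy group keeps C2–H in the alkene plane, the C2 aryl group sits pseudo-equatorial in the chair-like transition state, and C4 bonds to the alkene face anti to it, which gives the 2,3-trans relation (3R). C4 is controlled in the same transition state by the known preference of a hexenyl-type radical that carries a substituent on the radical carbon to close to the cis-1,2-disubstituted ring, which gives the 3,4-cis relation (4R); this is the weaker of the two effects and any 3,4-trans isomer would be removed by chromatography. The step needs site selectivity of 14 for the monosubstituted alkene over the 1,2-disubstituted enol ester, secured by the open CH2 terminus against a C3 that is flanked by the branched C2, and it needs addition to outrun hydrogen abstraction and azo coupling, for which 9 is kept concentrated, 13 is fed slowly in excess, the sparingly soluble Hantzsch ester stays dilute, and NaHCO3 takes up the HBF4 that would ionise the acid-labile C2–O1 bond.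

Step 9
Reactants: 17 [(2S,3R,4R)-2-[4-(benzyloxy)-3-methoxyphenyl]-4-[4-(benzyloxy)-3-methoxybenzyl]oxolan-3-yl]methyl stearate
Product: 18 [(2S,3R,4R)-2-(4-hydroxy-3-methoxyphenyl)-4-(4-hydroxy-3-methoxybenzyl)oxolan-3-yl]methyl stearate
Conditions: H2 (1 atm), 10 % Pd/C, EtOAc, rt, stopped at the uptake of two equivalents of H2
Reagents that add atoms: none
Why: Catalytic hydrogenolysis cleaves phenolic benzyl ethers far faster than the cyclic benzylic C2–O1 bond, so a neutral solvent, one atmosphere of hydrogen and a timely stop should leave the oxolane, the stearate and the three stereocentres intact.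

Compound list
1 | 4-(benzyloxy)-3-methoxybenzaldehyde (O-benzylvanillin) | COc1cc(C=O)ccc1OCc1ccccc1 | starting material
2 | bromomagnesium alkoxide of 3 | C#CC(O[Mg]Br)c1ccc(OCc2ccccc2)c(OC)c1 | intermediate
3 | rac-1-[4-(benzyloxy)-3-methoxyphenyl]prop-2-yn-1-ol | C#CC(O)c1ccc(OCc2ccccc2)c(OC)c1 | intermediate
4 | (S)-1-[4-(benzyloxy)-3-methoxyphenyl]prop-2-yn-1-ol | C#C[C@H](O)c1ccc(OCc2ccccc2)c(OC)c1 | intermediate
5 | allyl bromide | C=CCBr | starting material
6 | sodium alkoxide of 4 | C#C[C@H]([O-])c1ccc(OCc2ccccc2)c(OC)c1.[Na+] | intermediate
7 | (S)-4-[1-(allyloxy)prop-2-yn-1-yl]-1-(benzyloxy)-2-methoxybenzene | C#C[C@H](OCC=C)c1ccc(OCc2ccccc2)c(OC)c1 | intermediate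
8 | stearic acid | CCCCCCCCCCCCCCCCCC(=O)O | starting material
9 | (S,Z)-3-(allyloxy)-3-[4-(benzyloxy)-3-methoxyphenyl]prop-1-en-1-yl stearate | CCCCCCCCCCCCCCCCCC(=O)O/C=C\[C@H](OCC=C)c1ccc(OCc2ccccc2)c(OC)c1 | intermediate
10 | 2-methoxy-4-nitrophenol | COc1cc([N+](=O)[O-])ccc1O | starting material
11 | 1-(benzyloxy)-2-methoxy-4-nitrobenzene | COc1cc([N+](=O)[O-])ccc1OCc1ccccc1 | intermediate
12 | 4-(benzyloxy)-3-methoxyaniline | COc1cc(N)ccc1OCc1ccccc1 | intermediate
13 | 4-(benzyloxy)-3-methoxybenzenediazonium tetrafluoroborate | COc1cc([N+]#N)ccc1OCc1ccccc1.F[B-](F)(F)F | intermediate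
14 | 4-(benzyloxy)-3-methoxyphenyl radical | COc1c[c]ccc1OCc1ccccc1 | intermediate
15 | open-chain secondary radical at C4 (aryl adduct of 9) | CCCCCCCCCCCCCCCCCC(=O)O/C=C\[C@H](OC[CH]Cc1ccc(OCc2ccccc2)c(OC)c1)c1ccc(OCc2ccccc2)c(OC)c1 | intermediate
16 | cyclised alpha-acyloxy radical at C3a | CCCCCCCCCCCCCCCCCC(=O)O[CH][C@H]1[C@@H](Cc2ccc(OCc3ccccc3)c(OC)c2)CO[C@@H]1c1ccc(OCc2ccccc2)c(OC)c1 | intermediate
17 | [(2S,3R,4R)-2-[4-(benzyloxy)-3-methoxyphenyl]-4-[4-(benzyloxy)-3-methoxybenzyl]oxolan-3-yl]methyl stearate (O,O'-dibenzyl ether of 18) | CCCCCCCCCCCCCCCCCC(=O)OC[C@H]1[C@@H](Cc2ccc(OCc3ccccc3)c(OC)c2)CO[C@@H]1c1ccc(OCc2ccccc2)c(OC)c1 | intermediate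
18 | [(2S,3R,4R)-2-(4-hydroxy-3-methoxyphenyl)-4-(4-hydroxy-3-methoxybenzyl)oxolan-3-yl]methyl stearate | CCCCCCCCCCCCCCCCCC(=O)OC[C@H]1[C@@H](Cc2ccc(O)c(OC)c2)CO[C@@H]1c1ccc(O)c(OC)c1 | target

Total step count: 9. Longest linear sequence: 6 (steps 1, 2, 3, 4, 8, 9).

Steps most likely to fail

**Step 8.**
- **What may go wrong:**
  - Aryl radical 14 may be drained by hydrogen abstraction from Hantzsch ester, from the solvent, or from the activated C2–H and C5–H bonds of 9.
  - Radicals 15 and 16 may be captured at the terminal nitrogen of 13 (azo coupling) before ring closure or hydrogen transfer.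
  - Part of the addition may go to the enol ester.
  - The cis preference at C3/C4 may be small.
- **Fallback:** the C4a–aryl bond is made by a polar reaction and only the ring closure stays radical. It sets out from 7.
  - Epoxidation of the allyl group (mCPBA, NaHCO3, CH2Cl2) should give glycidyl ether F1 as a mixture of C4 epimers. The mixture is harmless, because C4 becomes planar later.
  - The aryl Grignard reagent F2 is made from commercial 1-(benzyloxy)-4-bromo-2-methoxybenzene and Mg. It is used in excess because the alkyne C–H consumes one equivalent.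
  - Under CuI catalysis (THF, −30 to 0 °C) it should open F1 at the terminal carbon C4a to give secondary alcohol F3.
  - An Appel reaction (I2, PPh3, imidazole) should give secondary iodide F4. Stearic acid 8 is then added to the alkyne under the conditions of step 4 to give iodo enol stearate F5.
  - Bu3SnH with Et3B/air at 0 °C or below then generates radical 15 directly from the C–I bond. It closes to 16 and takes hydrogen from the stannane, and the route is rejoined at 17.
  - No diazonium salt and no free aryl radical are present, and the low temperature should sharpen both diastereoselectivities.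

**Step 4.**
- **What may go wrong:**
  - The ruthenium centre may engage the 1,6-enyne as a whole, through vinylidene or metallacycle pathways that consume the allyl alkene.
  - It may isomerise the allyl ether to a propenyl ether, or add the acid in the Markovnikov sense.
  - The warm carboxylic acid may ionise the doubly activated C2–O bond, with erosion of enantiopurity.
- **Fallback:** the C3a–O bond is made by copper-catalysed oxidative coupling instead of alkyne addition. It sets out from 7.
  - Alkyne-selective hydroboration with pinacolborane (Cp2ZrHCl cat., Et3N cat., CH2Cl2, rt) should give E-alkenylboronate F6.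
  - KHF2 in aqueous MeOH converts this into potassium alkenyltrifluoroborate F7.
  - A Chan–Lam-type coupling with 8 (CuBr cat., DMAP, 4 Å molecular sieves, O2, MeCN, 60 °C) should give, with retention of geometry, E-enol stearate F8, the geometric isomer of 9.
  - Because C3a ends as CH2, the geometry does not appear in the product, so F8 is taken through the conditions of step 8. Radical 14 adds to give open-chain E radical F9, which closes to the same radical 16, and the route is rejoined at 17.
  - The price is the loss of the allylic-strain element. The 2,3-trans relation then rests only on the pseudo-equatorial aryl group.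

**Step 2.**
- **What may go wrong:**
  - The lipase may discriminate poorly between the two flat flanking groups, or may acylate the bulky 3,4-dialkoxyaryl substrate too slowly.
  - Any shortfall in enantiopurity is carried to the target, since no later step upgrades it, and half of the material is lost in any case.
- **Fallback:** reagent-controlled asymmetric reduction instead of resolution. It sets out from 3.
  - Oxidation with activated MnO2 (CH2Cl2, rt) should give aryl ethynyl ketone F10.
  - Midland reduction with (R)-Alpine-Borane (B-isopinocampheyl-9-borabicyclo[3.3.1]nonane from (+)-α-pinene; concentrated THF, rt; acetaldehyde, then ethanolamine work-up) distinguishes the linear ethynyl group from the aryl group by size.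
  - It should deliver hydride to the face that gives the (S)-alcohol, so the route is rejoined at 4 with all of the material in the wanted series.

Further compounds
F1 | step 8 | 2-({(1S)-1-[4-(benzyloxy)-3-methoxyphenyl]prop-2-yn-1-yl}oxymethyl)oxirane, both epimers at the oxirane carbon | C#C[C@H](OCC1CO1)c1ccc(OCc2ccccc2)c(OC)c1
F2 | step 8 | 4-(benzyloxy)-3-methoxyphenylmagnesium bromide | COc1cc([Mg]Br)ccc1OCc1ccccc1
F3 | step 8 | 1-[4-(benzyloxy)-3-methoxyphenyl]-3-{(1S)-1-[4-(benzyloxy)-3-methoxyphenyl]prop-2-yn-1-yl}oxypropan-2-ol, both epimers at C4 | C#C[C@H](OCC(O)Cc1ccc(OCc2ccccc2)c(OC)c1)c1ccc(OCc2ccccc2)c(OC)c1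
F4 | step 8 | corresponding secondary iodide at C4, both epimers | C#C[C@H](OCC(I)Cc1ccc(OCc2ccccc2)c(OC)c1)c1ccc(OCc2ccccc2)c(OC)c1
F5 | step 8 | (S,Z)-3-[4-(benzyloxy)-3-methoxyphenyl]-3-{3-[4-(benzyloxy)-3-methoxyphenyl]-2-iodopropoxy}prop-1-en-1-yl stearate, both epimers at C4 | CCCCCCCCCCCCCCCCCC(=O)O/C=C\[C@H](OCC(I)Cc1ccc(OCc2ccccc2)c(OC)c1)c1ccc(OCc2ccccc2)c(OC)c1
F6 | step 4 | 2-{(S,E)-3-(allyloxy)-3-[4-(benzyloxy)-3-methoxyphenyl]prop-1-en-1-yl}-4,4,5,5-tetramethyl-1,3,2-dioxaborolane | CC1(C)OB(/C=C/[C@H](OCC=C)c2ccc(OCc3ccccc3)c(OC)c2)OC1(C)C
F7 | step 4 | potassium {(S,E)-3-(allyloxy)-3-[4-(benzyloxy)-3-methoxyphenyl]prop-1-en-1-yl}trifluoroborate | [K+].F[B-](F)(F)/C=C/[C@H](OCC=C)c1ccc(OCc2ccccc2)c(OC)c1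
F8 | step 4 | (S,E)-3-(allyloxy)-3-[4-(benzyloxy)-3-methoxyphenyl]prop-1-en-1-yl stearate | CCCCCCCCCCCCCCCCCC(=O)O/C=C/[C@H](OCC=C)c1ccc(OCc2ccccc2)c(OC)c1
F9 | step 4 | open-chain secondary radical at C4 with E-enol stearate (aryl adduct of F8) | CCCCCCCCCCCCCCCCCC(=O)O/C=C/[C@H](OC[CH]Cc1ccc(OCc2ccccc2)c(OC)c1)c1ccc(OCc2ccccc2)c(OC)c1
F10 | step 2 | 1-[4-(benzyloxy)-3-methoxyphenyl]prop-2-yn-1-one | C#CC(=O)c1ccc(OCc2ccccc2)c(OC)c1
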